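**Retrosynthetic overview** (atom labels follow the benzofuran numbering of the target)
1. Target 16 ⇐ O-methylation of diosphenol 15 ⇐ α′-oxidation at C5 of the bicyclic vinylogous ester 12.
2. 12 ⇐ keto lactone 10: an intramolecular Claisen condensation (C7–C7a) closes the carbocycle, then the C2 hydroxyl recloses the O-ring as an enol ether.
3. 10 ⇐ lactone 7: α-allylation, then Mukaiyama–Michael addition to but-3-en-2-one anti to the C3 methyl sets the quaternary C3a.
4. 7 ⇐ anti homoallylic alcohol 3 by hydroboration and oxidative lactonisation.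
5. Key C2–C3 disconnection: 3 ⇐ 3,4,5-trimethoxybenzaldehyde 1 + (E)-crotylborane (asymmetric carbonyl crotylation). Ring order: five-membered O-ring first (as lactone), six-membered carbocycle second.

Assumption: charged transient species (metal enolates, ate complexes) are not numbered, every neutral compound that forms in the flask and reacts on is numbered, and small atom-donating reagents stand on the "Reagents that add atoms" lines.

**Step 1**
Reactants: 1 3,4,5-trimethoxybenzaldehyde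
Product: 3 (1S,2S)-2-methyl-1-(3,4,5-trimethoxyphenyl)but-3-en-1-ol, via borinate ester 2 (not isolated)
Conditions: (E)-crotyl-B(Ipc)2 [made in the flask: (E)-but-2-ene, n-BuLi, KOtBu, THF, −45 °C; (−)-Ipc2BOMe (from (+)-α-pinene), −78 °C; BF3·OEt2], THF/Et2O, −78 °C; then NaOH, H2O2, 0 °C → rt
Reagents that add atoms: (E)-crotyldiisopinocampheylborane, C/C=C/CB([C@@H]1C[C@@H]2C[C@H]([C@H]1C)C2(C)C)[C@@H]1C[C@@H]2C[C@H]([C@H]1C)C2(C)C
Why: Brown asymmetric crotylboration (carbonyl allylation) runs through a chair Zimmerman–Traxler transition state, so the (E)-crotyl geometry gives the anti (later 2,3-trans) relationship and the Ipc groups from (+)-α-pinene direct attack to the Si face of the aldehyde, setting C2 (S) and C3 (S) in the C2–C3 bond-forming event.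

**Step 2**
Reactants: 3 (1S,2S)-2-methyl-1-(3,4,5-trimethoxyphenyl)but-3-en-1-ol
Product: 5 (1S,2S)-2-methyl-1-(3,4,5-trimethoxyphenyl)butane-1,4-diol, via alkyl-9-BBN adduct 4 (not isolated)
Conditions: 9-BBN (2.2 equiv), THF, 0 °C → rt; then NaOH, H2O2, 0 °C
Reagents that add atoms: hydrogen peroxide, OO
Why: anti-Markovnikov hydroboration–oxidation of the terminal vinyl group with the bulky borane gives only the primary alcohol and touches neither stereocentre.

**Step 3**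
Reactants: 5 (1S,2S)-2-methyl-1-(3,4,5-trimethoxyphenyl)butane-1,4-diol
Product: 7 (4S,5S)-4-methyl-5-(3,4,5-trimethoxyphenyl)dihydrofuran-2(3H)-one (trans), via lactol 6 (not isolated)
Conditions: TEMPO (10 mol%), PhI(OAc)2 (2.5 equiv), CH2Cl2, rt
Reagents that add atoms: none
Why: TEMPO-catalysed oxidative lactonisation oxidises the primary alcohol selectively, the aldehyde is trapped by the secondary hydroxyl as a lactol and this is oxidised on to the γ-lactone, with the benzylic C–O bond never broken.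

**Step 4**
Reactants: 7 (4S,5S)-4-methyl-5-(3,4,5-trimethoxyphenyl)dihydrofuran-2(3H)-one
Product: 8 (3S,4S,5S)-3-allyl-4-methyl-5-(3,4,5-trimethoxyphenyl)dihydrofuran-2(3H)-one (3,4-trans major)
Conditions: LiN(iPr)2 (1.05 equiv), THF, −78 °C; allyl bromide, −78 → −30 °C
Reagents that add atoms: allyl bromide, C=CCBr
Why: lactone enolate alkylation (SN2) with a reactive allylic halide; the allyl group enters trans to the C4 methyl, but this centre is flattened again in step 5, so its ratio is immaterial.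

**Step 5**
Reactants: 8 (3S,4S,5S)-3-allyl-4-methyl-5-(3,4,5-trimethoxyphenyl)dihydrofuran-2(3H)-one
Product: 10 (3R,4S,5S)-3-allyl-4-methyl-3-(3-oxobutyl)-5-(3,4,5-trimethoxyphenyl)dihydrofuran-2(3H)-one, via silyl ketene acetal 9 (not isolated)
Conditions: LiN(iPr)2, THF, −78 °C; Me3SiCl; solvent switch to CH2Cl2; but-3-en-2-one/TiCl4 (premixed), −78 °C; H2O
Reagents that add atoms: but-3-en-2-one (methyl vinyl ketone), C=CC(C)=O
Why: Mukaiyama–Michael addition of the planar silyl ketene acetal to the TiCl4-activated enone occurs on the face anti to the adjacent C4 methyl, so the 3-oxobutyl chain ends trans and the allyl group cis to that methyl, which fixes the quaternary centre (future C3a, R) and supplies C4–C7.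

**Step 6**
Reactants: 10 (3R,4S,5S)-3-allyl-4-methyl-3-(3-oxobutyl)-5-(3,4,5-trimethoxyphenyl)dihydrofuran-2(3H)-one
Product: 12 (2S,3S,3aR)-3a-allyl-3-methyl-2-(3,4,5-trimethoxyphenyl)-3,3a,4,5-tetrahydro-1-benzofuran-6(2H)-one, via hydroxy dione 11 (not isolated)
Conditions: KOtBu (2.5 equiv), THF, 0 °C → rt; 1 M HCl; then pyridinium p-toluenesulfonate (cat.), toluene, 4 Å sieves, 60 °C
Reagents that add atoms: none
Why: intramolecular Claisen (Dieckmann-type) condensation of the methyl ketone enolate onto the lactone carbonyl is driven by formation of the 1,3-diketone enolate, and the freed benzylic hydroxyl then closes onto the only carbonyl it can reach to give the cyclic vinylogous ester on mild acid-catalysed dehydration, with no stereocentre touched.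

**Step 7**
Reactants: 12 (2S,3S,3aR)-3a-allyl-3-methyl-2-(3,4,5-trimethoxyphenyl)-3,3a,4,5-tetrahydro-1-benzofuran-6(2H)-one
Product: 13 (2S,3S,3aS,5RS)-3a-allyl-5-hydroxy-3-methyl-2-(3,4,5-trimethoxyphenyl)-3,3a,4,5-tetrahydro-1-benzofuran-6(2H)-one
Conditions: KN(SiMe3)2, THF, −78 °C; 2-(phenylsulfonyl)-3-phenyloxaziridine; AcOH quench
Reagents that add atoms: 2-(phenylsulfonyl)-3-phenyloxaziridine (Davis oxaziridine), O=S(=O)(c1ccccc1)N1OC1c1ccccc1
Why: the vinylogous ester can be deprotonated only at the α′ carbon C5 (C3a is quaternary) and the cross-conjugated enolate is hydroxylated by the Davis oxaziridine (enolate oxidation); the new C5 centre is irrelevant because it becomes sp2 in step 8.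

**Step 8**
Reactants: 13 (2S,3S,3aS,5RS)-3a-allyl-5-hydroxy-3-methyl-2-(3,4,5-trimethoxyphenyl)-3,3a,4,5-tetrahydro-1-benzofuran-6(2H)-one
Product: 15 (2S,3S,3aR)-3a-allyl-5-hydroxy-3-methyl-2-(3,4,5-trimethoxyphenyl)-3,3a-dihydro-1-benzofuran-6(2H)-one, via 1,2-diketone 14 (not isolated)
Conditions: Dess–Martin periodinane, pyridine, CH2Cl2, 0 °C → rt
Reagents that add atoms: none
Why: Dess–Martin oxidation of the α-hydroxy ketone gives the 5,6-diketone, which can enolise only toward C4 and tautomerises to the conjugated diosphenol under the buffered, non-acidic conditions.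

**Step 9**
Reactants: 15 (2S,3S,3aR)-3a-allyl-5-hydroxy-3-methyl-2-(3,4,5-trimethoxyphenyl)-3,3a-dihydro-1-benzofuran-6(2H)-one
Product: 16 (2S,3S,3aR)-3a-allyl-5-methoxy-3-methyl-2-(3,4,5-trimethoxyphenyl)-3,3a-dihydro-1-benzofuran-6(2H)-one
Conditions: MeI, K2CO3, acetone, rt
Reagents that add atoms: iodomethane, CI
Why: Williamson-type O-methylation of the acidic diosphenol proceeds on oxygen because C4 is shielded by the adjacent quaternary centre, and room temperature avoids Cope migration of the 3a-allyl group.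

**Compound list**
1 | 3,4,5-trimethoxybenzaldehyde | COc1cc(C=O)cc(OC)c1OC | starting material
2 | (1S,2S)-2-methyl-1-(3,4,5-trimethoxyphenyl)but-3-en-1-yl diisopinocampheylborinate | B(O[C@H](c1cc(OC)c(OC)c(OC)c1)[C@H](C=C)C)([C@@H]1C[C@@H]2C[C@H]([C@H]1C)C2(C)C)[C@@H]1C[C@@H]2C[C@H]([C@H]1C)C2(C)C | intermediate
3 | (1S,2S)-2-methyl-1-(3,4,5-trimethoxyphenyl)but-3-en-1-ol | C=C[C@H](C)[C@H](O)c1cc(OC)c(OC)c(OC)c1 | intermediate
4 | (1S,2S)-4-(9-borabicyclo[3.3.1]nonan-9-yl)-2-methyl-1-(3,4,5-trimethoxyphenyl)butan-1-ol | O[C@H](c1cc(OC)c(OC)c(OC)c1)[C@H](CCB1C2CCCC1CCC2)C | intermediate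
5 | (1S,2S)-2-methyl-1-(3,4,5-trimethoxyphenyl)butane-1,4-diol | OCC[C@H](C)[C@H](O)c1cc(OC)c(OC)c(OC)c1 | intermediate
6 | (4S,5S)-4-methyl-5-(3,4,5-trimethoxyphenyl)tetrahydrofuran-2-ol (anomer mixture) | C[C@H]1CC(O)O[C@@H]1c1cc(OC)c(OC)c(OC)c1 | intermediate
7 | (4S,5S)-4-methyl-5-(3,4,5-trimethoxyphenyl)dihydrofuran-2(3H)-one | C[C@H]1CC(=O)O[C@@H]1c1cc(OC)c(OC)c(OC)c1 | intermediate
8 | (3S,4S,5S)-3-allyl-4-methyl-5-(3,4,5-trimethoxyphenyl)dihydrofuran-2(3H)-one | C=CC[C@@H]1C(=O)O[C@H](c2cc(OC)c(OC)c(OC)c2)[C@H]1C | intermediate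
9 | {[(4S,5S)-3-allyl-4-methyl-5-(3,4,5-trimethoxyphenyl)-4,5-dihydrofuran-2-yl]oxy}trimethylsilane | C=CCC1=C(O[Si](C)(C)C)O[C@H](c2cc(OC)c(OC)c(OC)c2)[C@H]1C | intermediate
10 | (3R,4S,5S)-3-allyl-4-methyl-3-(3-oxobutyl)-5-(3,4,5-trimethoxyphenyl)dihydrofuran-2(3H)-one | C=CC[C@@]1(CCC(C)=O)C(=O)O[C@H](c2cc(OC)c(OC)c(OC)c2)[C@H]1C | intermediate
11 | (4R)-4-allyl-4-[(1S,2S)-1-hydroxy-1-(3,4,5-trimethoxyphenyl)propan-2-yl]cyclohexane-1,3-dione | C=CC[C@]1(CCC(=O)CC1=O)[C@H](C)[C@H](O)c1cc(OC)c(OC)c(OC)c1 | intermediate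
12 | (2S,3S,3aR)-3a-allyl-3-methyl-2-(3,4,5-trimethoxyphenyl)-3,3a,4,5-tetrahydro-1-benzofuran-6(2H)-one | C=CC[C@@]12CCC(=O)C=C1O[C@H](c1cc(OC)c(OC)c(OC)c1)[C@H]2C | intermediate
13 | (2S,3S,3aS,5RS)-3a-allyl-5-hydroxy-3-methyl-2-(3,4,5-trimethoxyphenyl)-3,3a,4,5-tetrahydro-1-benzofuran-6(2H)-one (C5 epimers) | C=CC[C@@]12CC(O)C(=O)C=C1O[C@H](c1cc(OC)c(OC)c(OC)c1)[C@H]2C | intermediate
14 | (2S,3S,3aS)-3a-allyl-3-methyl-2-(3,4,5-trimethoxyphenyl)-2,3,3a,4-tetrahydro-1-benzofuran-5,6-dione | C=CC[C@@]12CC(=O)C(=O)C=C1O[C@H](c1cc(OC)c(OC)c(OC)c1)[C@H]2C | intermediate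
15 | (2S,3S,3aR)-3a-allyl-5-hydroxy-3-methyl-2-(3,4,5-trimethoxyphenyl)-3,3a-dihydro-1-benzofuran-6(2H)-one | C=CC[C@@]12C=C(O)C(=O)C=C1O[C@H](c1cc(OC)c(OC)c(OC)c1)[C@H]2C | intermediate
16 | (2S,3S,3aR)-3a-allyl-5-methoxy-3-methyl-2-(3,4,5-trimethoxyphenyl)-3,3a-dihydro-1-benzofuran-6(2H)-one | C=CC[C@@]12C=C(OC)C(=O)C=C1O[C@H](c1cc(OC)c(OC)c(OC)c1)[C@H]2C | target

**Totals**
Total step count: 9. Longest linear sequence: 9 steps (1 → 16).

**Three steps most likely to fail, with fallbacks**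

Step 5 (quaternary centre by Mukaiyama–Michael addition: hindered ketene acetal, possible oxidative dimerisation, eroded facial selectivity). The fallback sets out from 8 and replaces the conjugate addition by an SN2 alkylation. Lactone 8 is deprotonated with LiN(iPr)2 in THF/DMPU at −78 °C and alkylated, again anti to the methyl group, with 2-(2-iodoethyl)-2-methyl-1,3-dioxolane. This gives (3R,4S,5S)-3-allyl-4-methyl-3-[2-(2-methyl-1,3-dioxolan-2-yl)ethyl]-5-(3,4,5-trimethoxyphenyl)dihydrofuran-2(3H)-one F1. Ketal hydrolysis with pyridinium p-toluenesulfonate in acetone/H2O at 50 °C comes back to the route at 10.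

Step 7 (α′-hydroxylation: incomplete enolisation or sulfonimine adducts). The fallback sets out from 12 and reaches the methoxy dienone through an epoxide instead of a hydroxy ketone. Dehydrogenation with 2-iodoxybenzoic acid in DMSO/toluene at 70 °C gives the cross-conjugated dienone (2S,3S,3aS)-3a-allyl-3-methyl-2-(3,4,5-trimethoxyphenyl)-3,3a-dihydro-1-benzofuran-6(2H)-one F2. Weitz–Scheffer epoxidation (H2O2, NaOH, MeOH, 0 °C) of the more electron-poor C4=C5 bond gives (2S,3S,3aR)-3a-allyl-4,5-epoxy-3-methyl-2-(3,4,5-trimethoxyphenyl)-3,3a,4,5-tetrahydro-1-benzofuran-6(2H)-one F3. NaOMe in MeOH (rt → 50 °C) opens the epoxide at C5 and eliminates the C4 hydroxyl, coming back to the route at 16 and bypassing 13 to 15.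

Step 8 (oxidation to the diosphenol: over-oxidation or C–C cleavage of the α-hydroxy ketone). The fallback sets out from 13 and inverts the order of methylation and unsaturation. Mild O-methylation (MeI, Ag2O, MeCN, rt) gives (2S,3S,3aS,5RS)-3a-allyl-5-methoxy-3-methyl-2-(3,4,5-trimethoxyphenyl)-3,3a,4,5-tetrahydro-1-benzofuran-6(2H)-one F4. Selenenylation at C5 (KN(SiMe3)2, THF, −78 °C; PhSeBr) gives (2S,3S,3aS,5RS)-3a-allyl-5-methoxy-3-methyl-5-(phenylselanyl)-2-(3,4,5-trimethoxyphenyl)-3,3a,4,5-tetrahydro-1-benzofuran-6(2H)-one F5. Oxidation (H2O2, pyridine, CH2Cl2, 0 °C) and selenoxide syn-elimination toward C4–H comes back to the route at 16, bypassing 14 and 15.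

**Further compounds**
F1 | step 5 | (3R,4S,5S)-3-allyl-4-methyl-3-[2-(2-methyl-1,3-dioxolan-2-yl)ethyl]-5-(3,4,5-trimethoxyphenyl)dihydrofuran-2(3H)-one | C=CC[C@@]1(CCC2(C)OCCO2)C(=O)O[C@H](c2cc(OC)c(OC)c(OC)c2)[C@H]1C
F2 | step 7 | (2S,3S,3aS)-3a-allyl-3-methyl-2-(3,4,5-trimethoxyphenyl)-3,3a-dihydro-1-benzofuran-6(2H)-one | C=CC[C@@]12C=CC(=O)C=C1O[C@H](c1cc(OC)c(OC)c(OC)c1)[C@H]2C
F3 | step 7 | (2S,3S,3aR)-3a-allyl-4,5-epoxy-3-methyl-2-(3,4,5-trimethoxyphenyl)-3,3a,4,5-tetrahydro-1-benzofuran-6(2H)-one (epoxide face not assigned) | C=CC[C@@]12C3OC3C(=O)C=C1O[C@H](c1cc(OC)c(OC)c(OC)c1)[C@H]2C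
F4 | step 8 | (2S,3S,3aS,5RS)-3a-allyl-5-methoxy-3-methyl-2-(3,4,5-trimethoxyphenyl)-3,3a,4,5-tetrahydro-1-benzofuran-6(2H)-one | C=CC[C@@]12CC(OC)C(=O)C=C1O[C@H](c1cc(OC)c(OC)c(OC)c1)[C@H]2C
F5 | step 8 | (2S,3S,3aS,5RS)-3a-allyl-5-methoxy-3-methyl-5-(phenylselanyl)-2-(3,4,5-trimethoxyphenyl)-3,3a,4,5-tetrahydro-1-benzofuran-6(2H)-one | C=CC[C@@]12CC(OC)([Se]c3ccccc3)C(=O)C=C1O[C@H](c1cc(OC)c(OC)c(OC)c1)[C@H]2C
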